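## The problem

The target is a monocyclic seco-terpenoid with a single cyclohexane ring, numbered here C1–C6. C1 is quaternary and carries a hydroxymethyl group and the C16 (3E,7E)-homofarnesyl chain. C2 carries a 3-hydroxypropyl arm, C3 is joined by a tetrasubstituted exocyclic alkene to Cα (methyl and formyl, formyl on the C2 side, Z), and C6 is a tertiary carbinol bearing a methyl group. C6, C1 and C2 are contiguous stereocentres, two of them fully substituted and adjacent, with the C6 hydroxyl, the C1 hydroxymethyl and the C2 arm on one face and the chain and C6 methyl on the other; the C1–C6 bond is therefore the hardest to make. No stereocentre lies outside the ring, so the three centres must be set together in one ordered event or relayed from each other, and the absolute configuration must come from a catalyst or from a temporary centre. The three trisubstituted chain alkenes exclude strong acids, ozone, peracids and catalytic hydrogenation; the enal can lose its geometry or epimerise C2 through γ-deprotonation, and the tertiary alcohol dehydrates under acid. Making the enal by olefination of a C3 ketone would be poor: that ketone is hindered, sits next to the C2 stereocentre and offers no control of geometry. The enabling feature is that the C6 oxygen and C3 are 1,4-related across the ring: re-forming the C3–O bond gives a 7-oxabicyclo[2.2.1]heptane, i.e. a furan (C3, C4, C5, C6 and the oxygen) that has added to a C1=C2 alkene. A second latent ring follows because the terminal carbon of the C2 arm and Cα are 1,5-related through C2–C3: an acyl bond between them closes a six-membered ring A (C3, Cα, C=O, two CH2, C2), and alkoxide cleavage of that ring releases the arm and the carbanion that opens the oxygen bridge.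

## Retrosynthesis

**22 ⇒ 20 (oxidation levels only).** No skeletal bond is cut: the formyl group of 22 is traced to a nitrile and the two primary alcohols to methyl esters, giving ester nitrile 20. A Cα ester would need reduction to the allylic alcohol and re-oxidation; the nitrile reaches the aldehyde level directly through aldimine 21, so one hydride reagent does all three reductions. The forward step must stop at the aldimine on the nitrile, take the hindered C1 ester through to the alcohol, and keep the alkene geometry.

**20 ⇒ 18 (reconnect C3–O and Cα–C(arm terminus)).** Re-forming the C3–O bond to the C6 oxygen and an acyl bond from the arm terminus to Cα turns 20 into tricyclic keto nitrile 18, a 7-oxanorbornane fused to cyclohexanone ring A. In the forward sense methoxide cleaves ring A by retro-Claisen reaction and the resulting carbanion 19 expels the bridging oxygen. This avoids olefinating a C3 ketone, reveals the tertiary alcohol without adding a methyl nucleophile to a ketone, and lets the size gap between cyano and methyl decide the alkene geometry (cyano on the crowded C2 side). Compound 18 is simpler in that the three stereocentres are locked in a rigid frame and no free hydroxyl is present. Cleavage and elimination must outrun proton transfer to 19 and ester condensation.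

**18 ⇒ 17 ⇒ 16 (cut C1–C6 and C2–C3).** Restoring the C4=C5 alkene gives oxanorbornene 17, and a retro-[4+2] opens both the bicycle and ring A to furan Z-enoate 16. Both hindered ring bonds and all three target stereocentres come from one suprafacial event, with relative configuration fixed by the Z geometry and the exo fold. An intermolecular furan cycloaddition with a tetrasubstituted dienophile would have no regiocontrol and a worse equilibrium; cutting C1–C6 alone leaves C2 to be set separately. Compound 16 has one stereocentre (Cα), no ring other than the furan, and splits into two halves. The forward reaction must bond a fully substituted alkene carbon to the methyl-bearing furan carbon, fold exo, let Cα choose the furan face, and be followed at once by saturation of 17 so that it cannot revert.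

**16 ⇒ 15 + 8 (cut C1=C2).** The enoate double bond is cut to keto aldehyde 15 and α-homofarnesyl phosphonate 8. This is the convergent junction, and it places the coupling at the bond whose geometry decides the C1 configuration; trifluoroethyl phosphonates are the most reliable route to trisubstituted enoates with the ester cis to the new substituent. Preparing the enoic acid first and acylating the nitrile with it would need two carboxyl groups to be told apart and wastes acyl donor. The olefination must be Z-selective and must choose the aldehyde over the hindered ketone.

**15 ⇒ 13 ⇒ 11 + 12; 11 ⇒ 10 ⇒ 9 (cut Cα–C(=O)).** The aldehyde of 15 is carried as the terminal alkene of 13. The Cα–acyl bond of 13 is cut to silyl ketene imine 11 and pent-4-enoic anhydride 12, so the quaternary stereocentre is built by catalytic asymmetric C-acylation in the step that joins the two pieces. Asymmetric methylation of an acyclic α-furyl β-keto ester or nitrile has much thinner precedent. Ketene imine 11 comes from racemic nitrile 10, itself one step from commercial ketone 9. The forward steps need high enantioselectivity with a 2-furyl group and an oxidative cleavage that spares the furan.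

**8 ⇒ 6 + 7; 6 ⇒ 5 ⇒ 3 ⇒ 2 ⇒ 1.** The bond between the phosphonate α-carbon and the chain is cut to commercial phosphonoacetate 7 and homofarnesyl iodide 6. The iodide comes from farnesol 1 by one-carbon homologation: oxidation to 2, methylenation to tetraene 3, terminal hydroboration (borane 4) to alcohol 5, and iodination. Cyanide displacement on farnesyl bromide would risk allylic transposition and conjugation. The alkylation must favour substitution over elimination, and the E alkenes must stay untouched.

## Roads not taken

**Alternative 1:** The cut is C1–C6. SmI2 reduces the methyl ketone of keto butenolide A2 to a ketyl that adds 6-exo to the butenolide β-carbon and gives spiro-lactone A1, with the C3 carbonyl masked as a dioxolane.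
- Merits: ketyl–alkene closures tolerate bonds between two fully substituted carbons, a samarium chelate between the new alkoxide and the lactone should set the C6 oxygen cis to the CH2O branch, and the resident C2 centre directs the closure. For forming the C1–C6 bond this road is better than the cycloaddition, which must make that bond reversibly against steric compression.
- Weak points: A1 contains only the ring. The C16 chain must be grown from the lactone carbonyl over several steps, including a trisubstituted E alkene. The C2 centre must be made enantioselectively beforehand. The unmasked C3 ketone, hindered and next to the epimerisable C2 centre, must still be olefinated to a tetrasubstituted enal of defined geometry.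
- Comparison: the chosen plan has chain, arm and Cα unit in place before any ring forms, obtains the alkylidene and its geometry from a fragmentation, and is shorter.

**Alternative 2:** The cut is C1–C2. Double silylation of keto δ-lactone A4 gives a ketene acetal at C1 and a Z-enol silane at C2=C3; a boat [3,3] shift forms C1–C2, breaks the C4–O bond and gives, after hydrolysis, cyclohexanone acid A3.
- Merits: the quaternary C1, with the chain already attached, and C2 are set together in an ordered transition state, and chirality is relayed from conventional carbinol centres of a mevalonolactone-like ring. In stereochemical pedigree this road is at least equal to the chosen one, which relies on a temporary centre.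
- Weak points: two enolisations must be controlled in one molecule. The ketone must enolise Z-selectively and away from the carbinol carbon, or the carboxylate is eliminated. The lactone enolate carries a β-silyloxy group. The forced boat joins a quaternary carbon to a substituted enol carbon. Afterwards the C3 ketone, now α to C2, again needs conversion to the Z-enal, and the acid must be reduced.
- Comparison: the chosen plan offers a pericyclic step with fixed relative topology, no carbonyl ever α to C2, and no late olefination.

**Alternative 3:** The cuts are C1–chain and C2–arm. Conjugate addition of homofarnesylmagnesium bromide A7 (with catalytic CuBr·SMe2) to C1 of enone acetonide A6, then trapping of the enolate at C2 with allyl iodide A8, gives ketone A5 in one flask; no ring is formed.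
- Merits: this is the most convergent road. The chain arrives whole, and the cis-fused acetonide ties the CH2O branch to the C6 oxygen, so the C1 configuration follows from C6 without a facial question. In step count to the fully substituted ring it is better than the chosen plan.
- Weak points: conjugate addition that creates a quaternary carbon next to fully substituted C6 is among the hardest cases. The C2 enolate lies beside the new quaternary centre, so C-allylation is slow and enolate equilibration, O-allylation and over-allylation compete. The face of allylation is uncertain. The allyl group must be hydroborated beside the chain. The C3 ketone, with epimerisable C2, again has to become the Z-enal.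
- Comparison: the chosen plan sets against the shorter ring assembly one step that forms both ring bonds and all three centres, and an alkylidene formed by elimination rather than olefination.

Key step: step 11

Remark on the chemistry: the sense of induction of the acylation catalyst with a 2-furyl ketene imine is not predicted; the catalyst antipode is chosen by correlation so that 13 is (R).
Remark on materials: 9 is the commercial acetyl derivative of 2-methylfuran; 7, 12 and both antipodes of the catalyst are purchased.

## Steps

Step 1
Reactants: 1 (2E,6E)-farnesol
Product: 2 (2E,6E)-farnesal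
Conditions: MnO2 (activated, excess), CH2Cl2, rt
Reagents that add atoms: none
Why: Allylic alcohol oxidation on manganese dioxide; the neutral heterogeneous oxidant leaves the 2E geometry and the remote alkenes untouched.

Step 2
Reactants: 2 (2E,6E)-farnesal
Product: 3 (3E,7E)-4,8,12-trimethyltrideca-1,3,7,11-tetraene
Conditions: Ph3PCH3Br, n-BuLi, THF, 0 °C; then 2, 0 °C → rt
Reagents that add atoms: methyltriphenylphosphonium bromide, C[P+](c1ccccc1)(c1ccccc1)c1ccccc1.[Br-]
Why: Wittig methylenation of an enal; no new stereo element arises and the 2E alkene becomes the 3E alkene of the diene.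

Step 3
Reactants: 3 (3E,7E)-4,8,12-trimethyltrideca-1,3,7,11-tetraene
Product: 5 (3E,7E)-4,8,12-trimethyltrideca-3,7,11-trien-1-ol (homofarnesol), via homofarnesyl-9-BBN 4 (not isolated)
Conditions: 9-BBN, THF, 0 °C → rt; then NaOH, H2O2, H2O, 0 °C → rt
Reagents that add atoms: hydrogen peroxide, OO
Why: Brown hydroboration–oxidation; 9-BBN adds anti-Markovnikov to the monosubstituted terminal alkene and ignores the trisubstituted ones, the standard route from geranial- and farnesal-derived dienes to the homo-alcohols.

Step 4
Reactants: 5 homofarnesol
Product: 6 (3E,7E)-1-iodo-4,8,12-trimethyltrideca-3,7,11-triene (homofarnesyl iodide)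
Conditions: I2, PPh3, imidazole, CH2Cl2, 0 °C → rt
Reagents that add atoms: iodine, II
Why: Appel-type iodination (Garegg–Samuelsson conditions); SN2 at a primary carbon under buffered conditions that leave the alkenes alone.

Step 5
Reactants: 6 homofarnesyl iodide; 7 methyl bis(2,2,2-trifluoroethyl)phosphonoacetate
Product: 8 methyl (5E,9E)-2-[bis(2,2,2-trifluoroethoxy)phosphoryl]-6,10,14-trimethylpentadeca-5,9,13-trienoate (racemic)
Conditions: NaH, 7 (1.5 equiv), DMSO/THF, rt; then 6, rt → 45 °C
Reagents that add atoms: none
Why: C-alkylation of a phosphonoacetate sodium salt by a primary iodide; the soft stabilised carbanion favours SN2 over E2, and excess 7 limits double alkylation.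

Step 6
Reactants: 9 2-acetyl-5-methylfuran
Product: 10 (±)-2-(5-methylfuran-2-yl)propanenitrile
Conditions: TosMIC, t-BuOK, EtOH (2 equiv), DME, 0 °C → rt
Reagents that add atoms: p-toluenesulfonylmethyl isocyanide, [C-]#[N+]CS(=O)(=O)c1ccc(C)cc1
Why: Van Leusen reductive cyanation converts an aryl or heteroaryl methyl ketone into the homologous nitrile in one step; the racemic centre is erased in step 7.

Step 7
Reactants: 10 (±)-2-(5-methylfuran-2-yl)propanenitrile
Product: 11 N-(tert-butyldimethylsilyl)-2-(5-methylfuran-2-yl)prop-1-en-1-imine (silyl ketene imine)
Conditions: LiN(i-Pr)2, THF, −78 °C; TBSCl, −78 °C → rt; filtration through Celite in pentane under argon, used crude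
Reagents that add atoms: tert-butyldimethylsilyl chloride, CC(C)(C)[Si](C)(C)Cl
Why: The anion of an α-aryl-α-alkyl nitrile is silylated on nitrogen by a bulky silyl chloride, the standard entry to silyl ketene imines.

Step 8
Reactants: 11 silyl ketene imine; 12 pent-4-enoic anhydride
Product: 13 (2R)-2-methyl-2-(5-methylfuran-2-yl)-3-oxohept-6-enenitrile
Conditions: planar-chiral catalyst Fe(η5-C5Ph5)(η5-C12H13N2), C12H13N2 = 4-(pyrrolidin-1-yl)pyrindinyl (5 mol %, antipode giving the R product), ClCH2CH2Cl, rt
Reagents that add atoms: none
Why: Catalytic enantioselective C-acylation of a silyl ketene imine: the catalyst and anhydride form a chiral acylpyridinium carboxylate, the carboxylate removes the silyl group, and the ion pair C-acylates the nitrile anion. The catalyst sets the quaternary centre; the reaction type is established for aryl(alkyl) ketene imines with simple anhydrides.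

Step 9
Reactants: 13 (2R)-2-methyl-2-(5-methylfuran-2-yl)-3-oxohept-6-enenitrile
Product: 15 (2R)-2-methyl-2-(5-methylfuran-2-yl)-3,6-dioxohexanenitrile, via vicinal diol 14 (not isolated)
Conditions: OsO4 (2 mol %), NaIO4, 2,6-lutidine, dioxane/H2O 3:1, rt
Reagents that add atoms: osmium tetroxide, O=[Os](=O)(=O)=O (catalytic oxygen carrier); sodium periodate, [Na+].[O-]I(=O)(=O)=O (stoichiometric oxygen source)
Why: Lemieux–Johnson cleavage (dihydroxylation, then periodate glycol cleavage in the same flask). The monosubstituted alkene reacts fastest, the furan is deactivated by the acyl- and cyano-bearing quaternary carbon, and Cα has no proton to lose.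

Step 10
Reactants: 15 keto aldehyde; 8 α-homofarnesyl phosphonate
Product: 16 methyl (2Z,7R)-7-cyano-7-(5-methylfuran-2-yl)-6-oxo-2-[(3E,7E)-4,8,12-trimethyltrideca-3,7,11-trien-1-yl]oct-2-enoate
Conditions: 8, KN(SiMe3)2, 18-crown-6, THF, −78 °C; then 15, −78 °C
Reagents that add atoms: none
Why: Still–Gennari olefination; the trifluoroethyl phosphonate with a dissociated potassium counter-ion eliminates fast from the first-formed adduct and gives the Z enoate (ester cis to the new CH2). The aldehyde reacts in preference to the ketone flanked by a quaternary carbon.

Step 11
Reactants: 16 furan Z-enoate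
Product: 17 methyl (4R,4aS,7R,8S,8aR)-4-cyano-4,7-dimethyl-3-oxo-8-[(3E,7E)-4,8,12-trimethyltrideca-3,7,11-trien-1-yl]-1,2,3,4,4a,7,8,8a-octahydro-4a,7-epoxynaphthalene-8-carboxylate (oxanorbornene: ester and ring A methylene exo, syn to the oxygen bridge; chain endo; cyano axial and methyl equatorial on ring A)
Conditions: Me2AlCl (2.5 equiv), CH2Cl2, −78 → −30 °C; Et3N then aq. NaHCO3 at −30 °C; crude kept at or below 0 °C
Reagents that add atoms: none
Why: Concerted suprafacial normal-demand [4+2] cycloaddition: the 2,5-disubstituted furan (HOMO raised by the methyl group) adds across the Z-enoate, whose LUMO is lowered by Me2AlCl on the ester carbonyl, and C1–C6 and C2–C3 form together. The closest known reaction type is the intramolecular Diels–Alder reaction of 2-alkylfurans carrying an activated alkene on a four-atom tether, run with methylaluminium chlorides at low temperature so that the adduct side of the equilibrium is favoured. The oxanorbornene closes as the cycloaddition ring itself (furan C2 and C5 onto the two alkene carbons), and ring A closes as the six-membered ring spanned by the tether (C3, Cα, C=O, two CH2, C2), fused exo, syn to the oxygen bridge, the only fold a four-atom tether allows without severe strain. C1 and C2 are set relative to each other by the Z geometry (ester and arm stay cis, chain trans), and C2, C3 and C6 relative to the bridge by the exo fold. The absolute sense of all four new centres comes from Cα: in the chair-like fold of ring A one Cα substituent must stand pseudo-axial beside the furan C3–H and the C2–H, the thin cyano group takes that place while methyl stays equatorial, and this exposes the furan face that leads to 17. The step needs exo selectivity, face selectivity and an equilibrium on the product side; the tether length, the cyano/methyl size gap and the low temperature are there to provide them. The minor-face isomer would be a diastereomer, removable by chromatography and returned to 16 by gentle warming. Crude 17 is reduced at once.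

Step 12
Reactants: 17 oxanorbornene cycloadduct
Product: 18 methyl (4R,4aS,7R,8S,8aR)-4-cyano-4,7-dimethyl-3-oxo-8-[(3E,7E)-4,8,12-trimethyltrideca-3,7,11-trien-1-yl]decahydro-4a,7-epoxynaphthalene-8-carboxylate
Conditions: dipotassium azodicarboxylate (KO2CN=NCO2K), AcOH, CH2Cl2/MeOH, −20 → 0 °C
Reagents that add atoms: none
Why: Diimide transfers two hydrogens syn to the strained disubstituted alkene of the oxanorbornene and leaves the trisubstituted chain alkenes alone. With the alkene gone the cycloaddition can no longer revert; no stereocentre is created.

Step 13
Reactants: 18 saturated tricyclic keto nitrile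
Product: 20 methyl (1S,2R,5Z,6S)-5-(1-cyanoethylidene)-2-hydroxy-6-(3-methoxy-3-oxopropyl)-2-methyl-1-[(3E,7E)-4,8,12-trimethyltrideca-3,7,11-trien-1-yl]cyclohexane-1-carboxylate, via sodium cyano carbanion 19 (not isolated)
Conditions: NaOMe (1.3 equiv, anhydrous), 15-crown-5, THF, −20 → 0 °C; AcOH at −20 °C
Reagents that add atoms: sodium methoxide, C[O-].[Na+]
Why: Retro-Claisen cleavage of a non-enolisable α-cyano ketone by methoxide gives the arm methyl ester and carbanion 19, which expels the bridging oxygen (E1cB, a retro-oxa-Michael reaction driven by release of bicyclic strain) to form C3=Cα and the C6 alkoxide. The linear cyano group takes the crowded C2 side and methyl the C4 side, giving the Z alkene; the aprotic medium keeps 19 from being protonated before it eliminates.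

Step 14
Reactants: 20 ester nitrile
Product: 22 (2Z)-2-[(2S,3R,4R)-4-hydroxy-3-(hydroxymethyl)-2-(3-hydroxypropyl)-4-methyl-3-[(3E,7E)-4,8,12-trimethyltrideca-3,7,11-trien-1-yl]cyclohexylidene]propanal (CNP0284886.2), via triol aldimine 21 (not isolated)
Conditions: i-Bu2AlH (8 equiv), CH2Cl2, −78 → 0 °C; aq. potassium sodium tartrate, then aq. citric acid (pH 4), 0 °C → rt
Reagents that add atoms: water, O
Why: i-Bu2AlH reduces both methyl esters to primary alcohols and adds once to the nitrile, stopping at the N-aluminated aldimine, which hydrolyses to the enal on mildly acidic work-up. Hydride adds 1,2, so the Z geometry is kept, and no stereocentre is touched.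

## Compound list

1 | (2E,6E)-farnesol | CC(C)=CCC/C(C)=C/CC/C(C)=C/CO | starting material
2 | (2E,6E)-farnesal | CC(C)=CCC/C(C)=C/CC/C(C)=C/C=O | intermediate
3 | (3E,7E)-4,8,12-trimethyltrideca-1,3,7,11-tetraene | CC(C)=CCC/C(C)=C/CC/C(C)=C/C=C | intermediate
4 | B-[(3E,7E)-4,8,12-trimethyltrideca-3,7,11-trien-1-yl]-9-borabicyclo[3.3.1]nonane | CC(C)=CCC/C(C)=C/CC/C(C)=C/CCB1C2CCCC1CCC2 | intermediate
5 | (3E,7E)-4,8,12-trimethyltrideca-3,7,11-trien-1-ol (homofarnesol) | CC(C)=CCC/C(C)=C/CC/C(C)=C/CCO | intermediate
6 | (3E,7E)-1-iodo-4,8,12-trimethyltrideca-3,7,11-triene | CC(C)=CCC/C(C)=C/CC/C(C)=C/CCI | intermediate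
7 | methyl bis(2,2,2-trifluoroethyl)phosphonoacetate | COC(=O)CP(=O)(OCC(F)(F)F)OCC(F)(F)F | starting material
8 | methyl (5E,9E)-2-[bis(2,2,2-trifluoroethoxy)phosphoryl]-6,10,14-trimethylpentadeca-5,9,13-trienoate (racemic) | CC(C)=CCC/C(C)=C/CC/C(C)=C/CCC(C(=O)OC)P(=O)(OCC(F)(F)F)OCC(F)(F)F | intermediate
9 | 2-acetyl-5-methylfuran | CC(=O)c1ccc(C)o1 | starting material
10 | (±)-2-(5-methylfuran-2-yl)propanenitrile | CC(C#N)c1ccc(C)o1 | intermediate
11 | N-(tert-butyldimethylsilyl)-2-(5-methylfuran-2-yl)prop-1-en-1-imine | CC(=C=N[Si](C)(C)C(C)(C)C)c1ccc(C)o1 | intermediate
12 | pent-4-enoic anhydride | C=CCCC(=O)OC(=O)CCC=C | starting material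
13 | (2R)-2-methyl-2-(5-methylfuran-2-yl)-3-oxohept-6-enenitrile | C=CCCC(=O)[C@](C)(C#N)c1ccc(C)o1 | intermediate
14 | (2R)-6,7-dihydroxy-2-methyl-2-(5-methylfuran-2-yl)-3-oxoheptanenitrile (both C6 epimers) | OCC(O)CCC(=O)[C@](C)(C#N)c1ccc(C)o1 | intermediate
15 | (2R)-2-methyl-2-(5-methylfuran-2-yl)-3,6-dioxohexanenitrile | O=CCCC(=O)[C@](C)(C#N)c1ccc(C)o1 | intermediate
16 | methyl (2Z,7R)-7-cyano-7-(5-methylfuran-2-yl)-6-oxo-2-[(3E,7E)-4,8,12-trimethyltrideca-3,7,11-trien-1-yl]oct-2-enoate | CC(C)=CCC/C(C)=C/CC/C(C)=C/CC/C(C(=O)OC)=C/CCC(=O)[C@](C)(C#N)c1ccc(C)o1 | intermediate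
17 | methyl (4R,4aS,7R,8S,8aR)-4-cyano-4,7-dimethyl-3-oxo-8-[(3E,7E)-4,8,12-trimethyltrideca-3,7,11-trien-1-yl]-1,2,3,4,4a,7,8,8a-octahydro-4a,7-epoxynaphthalene-8-carboxylate | CC(C)=CCC/C(C)=C/CC/C(C)=C/CC[C@]1(C(=O)OC)[C@H]2CCC(=O)[C@](C)(C#N)[C@]23C=C[C@@]1(C)O3 | intermediate
18 | methyl (4R,4aS,7R,8S,8aR)-4-cyano-4,7-dimethyl-3-oxo-8-[(3E,7E)-4,8,12-trimethyltrideca-3,7,11-trien-1-yl]decahydro-4a,7-epoxynaphthalene-8-carboxylate | CC(C)=CCC/C(C)=C/CC/C(C)=C/CC[C@]1(C(=O)OC)[C@H]2CCC(=O)[C@](C)(C#N)[C@]23CC[C@@]1(C)O3 | intermediate
19 | sodium carbanion from ring A cleavage of 18: 7-oxanorbornane with 1-cyanoethanide on bridgehead C3, exo 3-methoxy-3-oxopropyl arm on C2, exo methyl ester and endo homofarnesyl on C1, methyl on bridgehead C6 | CC(C)=CCC/C(C)=C/CC/C(C)=C/CC[C@]1(C(=O)OC)[C@@H](CCC(=O)OC)[C@@]2(CC[C@@]1(C)O2)[C-](C)C#N.[Na+] | intermediate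
20 | methyl (1S,2R,5Z,6S)-5-(1-cyanoethylidene)-2-hydroxy-6-(3-methoxy-3-oxopropyl)-2-methyl-1-[(3E,7E)-4,8,12-trimethyltrideca-3,7,11-trien-1-yl]cyclohexane-1-carboxylate | CC(C)=CCC/C(C)=C/CC/C(C)=C/CC[C@]1(C(=O)OC)[C@@H](CCC(=O)OC)/C(=C(/C)C#N)CC[C@@]1(C)O | intermediate
21 | (2Z)-2-[(2S,3R,4R)-4-hydroxy-3-(hydroxymethyl)-2-(3-hydroxypropyl)-4-methyl-3-[(3E,7E)-4,8,12-trimethyltrideca-3,7,11-trien-1-yl]cyclohexylidene]propan-1-imine | CC(C)=CCC/C(C)=C/CC/C(C)=C/CC[C@]1(CO)[C@@H](CCCO)/C(=C(/C)C=N)CC[C@@]1(C)O | intermediate
22 | (2Z)-2-[(2S,3R,4R)-4-hydroxy-3-(hydroxymethyl)-2-(3-hydroxypropyl)-4-methyl-3-[(3E,7E)-4,8,12-trimethyltrideca-3,7,11-trien-1-yl]cyclohexylidene]propanal | CC(C)=CCC/C(C)=C/CC/C(C)=C/CC[C@]1(CO)[C@@H](CCCO)/C(=C(/C)C=O)CC[C@@]1(C)O | target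

## Step count and least certain steps

Total: 14 steps. Longest linear sequence: 10 steps (1 → 22 through steps 1–5 and 10–14); the furan branch (steps 6–9) joins at step 10.

**Step 11 (key step).** The C1–C6 bond joins a fully substituted alkene carbon to the methyl-bearing furan carbon, so cycloreversion may keep the equilibrium on the side of 16 at any temperature where the forward reaction is fast. The Lewis acid may also start ene or cation–alkene reactions of the chain, and the cyano/methyl bias may not separate the two furan faces well enough. Fallback: give up accumulating the adduct and drain the equilibrium instead. Compound 16 is heated with p-toluenesulfonyl hydrazide and NaOAc in DME at 85 °C, so that diimide, generated continuously, reduces the strained alkene of each molecule of 17 as it forms; the hindered enoate and the furan are reduced far more slowly. This sets out from 16 and returns at 18, and makes no compound outside the list (F0).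

**Step 8.** A 2-furyl ketene imine and a pentenoyl donor lie outside the tested range, so the acylation may be poorly enantioselective or may go on nitrogen; the sense of induction is unknown. Fallback: nitrile 10 is deprotonated with LiN(i-Pr)2 and added to pent-4-enoyl chloride at −78 °C to give racemic 2-methyl-2-(5-methylfuran-2-yl)-3-oxohept-6-enenitrile F1. Preparative chromatography on a chiral stationary phase then delivers 13 and sets aside the (2S)-enantiomer F2. This sets out from 10 and returns at 13; the same separation would also polish a partial enantiomeric excess from the catalytic step.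

**Step 9.** The osmium/periodate system may oxidise the furan, and the 1,4-keto aldehyde may condense with itself in the buffered medium. Fallback: the aldehyde is carried masked.
- Commercial methyl 4,4-dimethoxybutanoate is saponified to 4,4-dimethoxybutanoic acid F3 and dehydrated with dicyclohexylcarbodiimide to 4,4-dimethoxybutanoic anhydride F4.
- Ketene imine 11 is acylated with F4 under the catalyst of step 8 to give (2R)-6,6-dimethoxy-2-methyl-2-(5-methylfuran-2-yl)-3-oxohexanenitrile F5.
- Mild hydrolysis (pyridinium p-toluenesulfonate, acetone/H2O) gives 15.

This sets out from 11 and returns at 15.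

**Step 13.** Carbanion 19 may be protonated before it expels the bridge, stalling at the Cα–H nitrile. The alkoxide formed may promote Claisen condensation of the arm ester onto the C1 ester, and attack at the hindered ketone may be slow; poor geometric control would follow from a stalled, stepwise course. Fallback: the cleavage and the elimination are separated, and the arm is protected as a carboxylate.
- LiOH in THF/H2O cleaves ring A of 18 to the Cα–H nitrile carboxylic acid F6 (both Cα epimers).
- LiN(i-Pr)2 (3 equiv, THF, −78 → −40 °C) deprotonates only the nitrile α-carbon, since the carboxylate is inert, and the E1cB opening gives the hydroxy acid alkenyl nitrile F7.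
- Me3SiCHN2 in MeOH/toluene re-forms the methyl ester and gives 20.

This sets out from 18 and returns at 20.

**Step 14.** The excess hydride needed for the hindered C1 ester may carry the nitrile past the aldimine, or the nitrile may lag behind. The aldimine hydrolysis may need acidity that endangers the chain alkenes and the tertiary alcohol, and geometry may erode through a metallo-enamine. Fallback: the reductions are split. LiBH4 (THF, MeOH 2 equiv, 0 → 40 °C) reduces both esters of 20 and leaves the nitrile, giving the triol nitrile F8. With only the nitrile left, i-Bu2AlH (5 equiv, toluene, −78 °C) and hydrolysis on wet silica gel give 22. This sets out from 20 and returns at 22.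

## Further compounds

F0 | step 11 | none | none
F1 | step 8 | racemic 2-methyl-2-(5-methylfuran-2-yl)-3-oxohept-6-enenitrile | C=CCCC(=O)C(C)(C#N)c1ccc(C)o1
F2 | step 8 | (2S)-2-methyl-2-(5-methylfuran-2-yl)-3-oxohept-6-enenitrile | C=CCCC(=O)[C@@](C)(C#N)c1ccc(C)o1
F3 | step 9 | 4,4-dimethoxybutanoic acid | COC(OC)CCC(=O)O
F4 | step 9 | 4,4-dimethoxybutanoic anhydride | COC(OC)CCC(=O)OC(=O)CCC(OC)OC
F5 | step 9 | (2R)-6,6-dimethoxy-2-methyl-2-(5-methylfuran-2-yl)-3-oxohexanenitrile | COC(OC)CCC(=O)[C@](C)(C#N)c1ccc(C)o1
F6 | step 13 | 7-oxanorbornane carboxylic acid with 1-cyanoethyl on bridgehead C3 (both Cα epimers), exo 2-carboxyethyl arm on C2, exo methyl ester and endo homofarnesyl on C1 | CC(C)=CCC/C(C)=C/CC/C(C)=C/CC[C@]1(C(=O)OC)[C@@H](CCC(=O)O)[C@@]2(CC[C@@]1(C)O2)C(C)C#N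
F7 | step 13 | 3-[(1S,2S,3R,6Z)-6-(1-cyanoethylidene)-3-hydroxy-2-(methoxycarbonyl)-3-methyl-2-[(3E,7E)-4,8,12-trimethyltrideca-3,7,11-trien-1-yl]cyclohexyl]propanoic acid | CC(C)=CCC/C(C)=C/CC/C(C)=C/CC[C@]1(C(=O)OC)[C@@H](CCC(=O)O)/C(=C(/C)C#N)CC[C@@]1(C)O
F8 | step 14 | (2Z)-2-[(2S,3R,4R)-4-hydroxy-3-(hydroxymethyl)-2-(3-hydroxypropyl)-4-methyl-3-[(3E,7E)-4,8,12-trimethyltrideca-3,7,11-trien-1-yl]cyclohexylidene]propanenitrile | CC(C)=CCC/C(C)=C/CC/C(C)=C/CC[C@]1(CO)[C@@H](CCCO)/C(=C(/C)C#N)CC[C@@]1(C)O
A1 | alternative 1 | spiro-lactone cyclohexanol | O=C1C[C@]2(CO1)[C@@H](CCCO[Si](C)(C)C(C)(C)C)C3(OCCO3)CC[C@@]2(C)O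
A2 | alternative 1 | keto butenolide (methyl ketone, dioxolane at C3, butenolide on C2) | CC(=O)CCC1(OCCO1)[C@H](CCCO[Si](C)(C)C(C)(C)C)C2=CC(=O)OC2
A3 | alternative 2 | cyclohexanone acid | CC(C)=CCC/C(C)=C/CC/C(C)=C/CC[C@]1(C(=O)O)[C@@H](CCCO[Si](C)(C)C(C)(C)C)C(=O)CC[C@@]1(C)O[Si](CC)(CC)CC
A4 | alternative 2 | keto δ-lactone (C1 epimers; ketone side chain on the carbinol carbon) | CC(C)=CCC/C(C)=C/CC/C(C)=C/CCC1C(=O)O[C@H](C(=O)CCCCO[Si](C)(C)C(C)(C)C)C[C@@]1(C)O[Si](CC)(CC)CC
A5 | alternative 3 | 2-allyl-3,3-disubstituted cyclohexanone acetonide | CC(C)=CCC/C(C)=C/CC/C(C)=C/CC[C@]1(COC(C)(C)O2)[C@@H](CC=C)C(=O)CC[C@]12C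
A6 | alternative 3 | acetonide-fused enone | CC1(C)OCC2=CC(=O)CC[C@@]2(C)O1
A7 | alternative 3 | homofarnesylmagnesium bromide | CC(C)=CCC/C(C)=C/CC/C(C)=C/CC[Mg]Br
A8 | alternative 3 | allyl iodide | C=CCI
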